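**Retrosynthetic overview**
- Target 24 ⇐ (desilylation, C5′ angeloylation, CBS reduction, silylation) ⇐ aldol adduct 20 ⇐ aldol disconnection of C3′–C4′ into the C10 ring A enal 15 and the C5 methyl ketone 17. Side-chain numbering: C1′ (=CH2), C2′, C3′ (carbinol), C4′ (CH2), C5′, C6′ (C(CH3)2O).
- Enabling feature: the C3′ carbinol is 1,3 to the oxygenated C5′ (aldol retron). C5′ is flanked by the fully substituted C6′, so only the C4′ methyl of the ketone can enolise. C3′ hangs on the sp2 carbon C2′ carried by C5 of the cyclohexane (ring A), so the aldehyde partner is a non-enolisable 2-substituted acrolein.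
- Enal 15 ⇐ allylic oxidation of the isopropenyl group of 13 ⇐ tetraol 8 (stannylene-directed C1 angeloylation, silylation) ⇐ directed epoxidation and trans-diaxial opening (C2, C3), Luche reduction (C1), Mitsunobu inversion (C6), α′-hydroxylation ⇐ (S)-carvone.
- Rings: the only carbocycle (ring A) is taken intact from (S)-carvone. No ring is built apart from a temporary oxirane made in step 4 and opened in step 5.

Key step: step 11

**Remarks**
- Ring intermediates use carvone numbering: C1 = former C=O (later the ring angelate carbon), C2 = methyl-bearing carbon, C3, C4 (CH2), C5 = carbon bearing the isopropenyl/side chain, C6. β = face of the C5 substituent, α = opposite face. TES = triethylsilyl, Ang = angeloyl = (Z)-2-methylbut-2-enoyl.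
- Commercial starting materials: 1, 9, 16.
- Assumption: Ipc2B enolates of methyl ketones are taken to add to 2-substituted enals with the usual sense of induction, the (−)-reagent (from (+)-α-pinene) attacking the re face required here; if the opposite sense is found, (+)-Ipc2BCl is used in step 11.

**Step 1**
Reactants: 1 (S)-(+)-carvone
Product: 3 trans-6-hydroxycarvone (5R,6R; 6α-OH), via sodium dienolate 2 (not isolated)
Conditions: NaN(SiMe3)2, THF, −78 °C; then 3-phenyl-2-(phenylsulfonyl)oxaziridine, −78 °C; aq. NH4Cl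
Reagents that add atoms: 3-phenyl-2-(phenylsulfonyl)oxaziridine, O=S(=O)(N1OC1c1ccccc1)c1ccccc1
Why: Kinetic α′-deprotonation at C6 (the only enolisable α-position) and Davis oxaziridine hydroxylation of the dienolate should deliver oxygen anti to the adjacent C5 isopropenyl group, giving mainly the trans (6α) alcohol.

**Step 2**
Reactants: 3 trans-6-hydroxycarvone
Product: 4 cis-6-(4-nitrobenzoyloxy)carvone (5R,6S; 6β-ester)
Conditions: 4-O2NC6H4CO2H, PPh3, DIAD, toluene, 0 °C → rt
Reagents that add atoms: 4-nitrobenzoic acid, O=C(O)c1ccc(cc1)[N+](=O)[O-]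
Why: Mitsunobu esterification proceeds by SN2 inversion at the carbonyl-activated C6 carbinol, placing the C6 oxygen cis (β) to the C5 isopropenyl group.

**Step 3**
Reactants: 4 cis-6-(4-nitrobenzoyloxy)carvone
Product: 5 1β-hydroxy-6β-(4-nitrobenzoyloxy) allylic alcohol (6-acyloxy-cis-carveol, 1R,5R,6S)
Conditions: NaBH4, CeCl3·7H2O, MeOH, −78 °C
Reagents that add atoms: none
Why: Luche 1,2-reduction; hydride should attack C1 from the α face, anti to the pseudo-axial C6 acyloxy group (the same axial attack that gives cis-carveol from carvone), setting the 1β-OH.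

**Step 4**
Reactants: 5 allylic alcohol
Product: 6 2β,3β-epoxy-1β-hydroxy-6β-(4-nitrobenzoyloxy) compound
Conditions: VO(acac)2 (cat.), t-BuOOH, CH2Cl2, 0 °C → rt
Reagents that add atoms: tert-butyl hydroperoxide, CC(C)(C)OO
Why: Vanadium-catalysed hydroxyl-directed epoxidation delivers oxygen to the C2=C3 alkene syn to the 1β-OH and leaves the isopropenyl group untouched.

**Step 5**
Reactants: 6 epoxy alcohol ester
Product: 8 2α-methyl-5β-(prop-1-en-2-yl)cyclohexane-1β,2β,3α,6β-tetrol (1S,2R,3S,5R,6S), via epoxy diol 7 (not isolated)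
Conditions: KOH, DMSO/H2O, 80 °C; then HCl to pH 6
Reagents that add atoms: water, O
Why: Saponification of the 4-nitrobenzoate is followed by hydroxide opening of the trisubstituted epoxide at the secondary C3 in the trans-diaxial (Fürst–Plattner) mode, inverting C3 (3α-OH) and retaining the 2β-OH; the cis-disposed alkoxides cannot attack the oxirane from the rear.

**Step 6**
Reactants: 9 angelic acid
Product: 10 angelic 2,4,6-trichlorobenzoic anhydride (used as a filtered toluene solution)
Conditions: 2,4,6-Cl3C6H2COCl, Et3N, toluene, rt; filter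
Reagents that add atoms: 2,4,6-trichlorobenzoyl chloride, O=C(Cl)c1c(Cl)cc(Cl)cc1Cl
Why: Yamaguchi-type mixed anhydride formation activates angelic acid without a nucleophilic catalyst, so the Z geometry should be kept.

**Step 7**
Reactants: 8 tetraol; 10 mixed anhydride
Product: 12 1-O-angeloyl tetraol (1β-OAng, 2β,3α,6β-triol), via stannylene acetal 11 (not isolated)
Conditions: Bu2SnO, MeOH, reflux; evaporate; then 10, toluene, 0 °C → rt
Reagents that add atoms: none
Why: Dibutylstannylene-mediated regioselective acylation: C1–O is the equatorial partner of both cis-1,2-diol pairs (C1/C6 and C1/C2) and is the activated oxygen, and it should attack the unhindered angeloyl carbonyl of 10.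

**Step 8**
Reactants: 12 mono-angelate triol
Product: 13 2,3,6-tris-O-TES ether of 12
Conditions: TESOTf, 2,6-lutidine, CH2Cl2, −78 → 0 °C
Reagents that add atoms: triethylsilyl triflate, CC[Si](CC)(CC)OS(=O)(=O)C(F)(F)F
Why: Silyl triflate silylation caps the two secondary hydroxyls and the tertiary one, and the ester is inert.

**Step 9**
Reactants: 13 tris-TES ether
Product: 15 ring A enal (2-substituted acrolein on C5), via allylic alcohol 14 (not isolated)
Conditions: SeO2 (0.5 equiv), t-BuOOH, CH2Cl2, rt; then MnO2, CH2Cl2, rt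
Reagents that add atoms: tert-butyl hydroperoxide, CC(C)(C)OO
Why: SeO2 allylic oxidation (ene reaction then [2,3]-shift) of the 1,1-disubstituted alkene should occur at the methyl group in preference to the hindered ring methine, MnO2 converges the allylic alcohol to the enal, and the electron-poor angelate alkene should not react.

**Step 10**
Reactants: 16 3-hydroxy-3-methylbutan-2-one
Product: 17 3-methyl-3-(triethylsilyloxy)butan-2-one
Conditions: TESOTf, 2,6-lutidine, CH2Cl2, 0 °C
Reagents that add atoms: triethylsilyl triflate, CC[Si](CC)(CC)OS(=O)(=O)C(F)(F)F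
Why: Standard silylation of the tertiary alcohol removes the acidic proton before enolisation.

**Step 11**
Reactants: 17 silyloxy methyl ketone; 15 ring A enal
Product: 20 (3′R)-β-hydroxy ketone (aldol adduct; C5′ ketone, C6′-OTES), via enol borinate 18 (not isolated), via boron aldolate 19 (not isolated)
Conditions: (−)-Ipc2BCl, Et3N, Et2O, 0 °C; then 15, −78 → −20 °C; H2O2, pH 7 buffer, MeOH, 0 °C
Reagents that add atoms: none
Why: (−)-Ipc2BCl/Et3N converts 17 into the enol diisopinocampheylborinate 18 (only the C4′ methyl has α-hydrogens, C6′ being fully substituted), which adds to the aldehyde of 15 through a closed six-membered boron-bound transition state to give aldolate 19, cleaved oxidatively to 20. The closest known reaction type is the Paterson Ipc2BCl-mediated aldol of methyl ketones with 2-substituted enals, as used for late fragment unions in polyketide synthesis. No ring is closed; only the cyclic transition state is transient. The single new stereocentre C3′ (R) is set by the Ipc ligands on boron (reagent control, re-face attack), with only a weak bias expected from the remote ring stereocentre C5. The step needs 1,2- rather than 1,4-addition and no γ-deprotonation of the enal, which the boron enolate, the weakly basic medium and the low temperature should secure, and the angelate and silyl ethers are inert. In one operation the C10 and C5 halves are joined, the C15 skeleton is completed and the C5′ carbonyl is placed 1,3 to the new carbinol for the anti-selective reduction.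

**Step 12**
Reactants: 20 aldol adduct
Product: 21 3′-O-TES ether of 20
Conditions: TESOTf, 2,6-lutidine, CH2Cl2, −78 °C
Reagents that add atoms: triethylsilyl triflate, CC[Si](CC)(CC)OS(=O)(=O)C(F)(F)F
Why: Silylation masks the C3′ hydroxyl so that the later acylation can only reach C5′–OH and the reduction is under catalyst control.

**Step 13**
Reactants: 21 β-silyloxy ketone
Product: 22 (3′R,5′R)-5′-alcohol (3′,5′-anti)
Conditions: (S)-1-methyl-3,3-diphenyltetrahydro-1H,3H-pyrrolo[1,2-c][1,3,2]oxazaborole (cat.), catecholborane, toluene, −78 → −40 °C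
Reagents that add atoms: none
Why: Corey–Bakshi–Shibata reduction; with C(CH3)2OTES as the large and C4′H2 as the small ketone substituent the (S)-catalyst should give the 5′R alcohol (same sense as acetophenone → (R)-alcohol), and catecholborane spares the alkenes and esters.

**Step 14**
Reactants: 22 5′-alcohol; 10 mixed anhydride
Product: 23 penta-TES bis-angelate
Conditions: 10 (excess), Et3N, toluene, 80 °C
Reagents that add atoms: none
Why: Thermal acylation of the hindered secondary alcohol by the Yamaguchi-type mixed anhydride without a nucleophilic catalyst should avoid Z → E isomerisation, and with no alkoxide present silyl migration from the neighbouring oxygens is not expected.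

**Step 15**
Reactants: 23 penta-TES bis-angelate
Product: 24 CNP0108485.1 (target)
Conditions: HF·pyridine, pyridine, THF, 0 °C → rt
Reagents that add atoms: none
Why: Buffered fluoride desilylation should remove the three secondary and two tertiary TES groups without base, so the angelates should neither migrate to the cis-vicinal hydroxyls nor isomerise.

**Compound list**
1 | (S)-(+)-carvone, (5S)-2-methyl-5-(prop-1-en-2-yl)cyclohex-2-en-1-one | C=C(C)[C@H]1CC=C(C)C(=O)C1 | starting material
2 | sodium dienolate of 1 (O–C1=C6), formed in situ | C=C(C)[C@H]1CC=C(C)C([O-])=C1.[Na+] | intermediate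
3 | trans-6-hydroxycarvone, (5R,6R)-6-hydroxy-2-methyl-5-(prop-1-en-2-yl)cyclohex-2-en-1-one | C=C(C)[C@H]1CC=C(C)C(=O)[C@@H]1O | intermediate
4 | cis-6-(4-nitrobenzoyloxy)carvone (5R,6S) | C=C(C)[C@H]1CC=C(C)C(=O)[C@H]1OC(=O)c1ccc(cc1)[N+](=O)[O-] | intermediate
5 | 1β-hydroxy-6β-(4-nitrobenzoyloxy)-2-methyl-5β-(prop-1-en-2-yl)cyclohex-2-ene | C=C(C)[C@H]1CC=C(C)[C@@H](O)[C@H]1OC(=O)c1ccc(cc1)[N+](=O)[O-] | intermediate
6 | 2β,3β-epoxide of 5 | C=C(C)[C@H]1C[C@H]2O[C@@]2(C)[C@@H](O)[C@H]1OC(=O)c1ccc(cc1)[N+](=O)[O-] | intermediate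
7 | 2β,3β-epoxy-1β,6β-diol, formed in situ | C=C(C)[C@H]1C[C@H]2O[C@@]2(C)[C@@H](O)[C@H]1O | intermediate
8 | 2α-methyl-5β-(prop-1-en-2-yl)cyclohexane-1β,2β,3α,6β-tetrol | C=C(C)[C@H]1C[C@H](O)[C@@](C)(O)[C@@H](O)[C@H]1O | intermediate
9 | angelic acid, (Z)-2-methylbut-2-enoic acid | O=C(O)/C(C)=C\C | starting material
10 | angelic 2,4,6-trichlorobenzoic anhydride | O=C(OC(=O)c1c(Cl)cc(Cl)cc1Cl)/C(C)=C\C | intermediate
11 | 1,6-O-dibutylstannylene acetal of 8, formed in situ | C=C(C)[C@H]1C[C@H](O)[C@@](C)(O)[C@H]2O[Sn](CCCC)(CCCC)O[C@@H]12 | intermediate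
12 | 1β-O-angeloyl derivative of 8 (2β,3α,6β-triol) | C=C(C)[C@H]1C[C@H](O)[C@@](C)(O)[C@@H](OC(=O)/C(C)=C\C)[C@H]1O | intermediate
13 | 2,3,6-tris-O-TES ether of 12 | C=C(C)[C@H]1C[C@H](O[Si](CC)(CC)CC)[C@@](C)(O[Si](CC)(CC)CC)[C@@H](OC(=O)/C(C)=C\C)[C@H]1O[Si](CC)(CC)CC | intermediate
14 | allylic alcohol (isopropenyl CH3 of 13 → CH2OH), formed in situ | C=C(CO)[C@H]1C[C@H](O[Si](CC)(CC)CC)[C@@](C)(O[Si](CC)(CC)CC)[C@@H](OC(=O)/C(C)=C\C)[C@H]1O[Si](CC)(CC)CC | intermediate
15 | ring A enal (isopropenyl CH3 of 13 → CHO) | C=C(C=O)[C@H]1C[C@H](O[Si](CC)(CC)CC)[C@@](C)(O[Si](CC)(CC)CC)[C@@H](OC(=O)/C(C)=C\C)[C@H]1O[Si](CC)(CC)CC | intermediate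
16 | 3-hydroxy-3-methylbutan-2-one | CC(=O)C(C)(C)O | starting material
17 | 3-methyl-3-(triethylsilyloxy)butan-2-one | CC(=O)C(C)(C)O[Si](CC)(CC)CC | intermediate
18 | enol diisopinocampheylborinate of 17, formed in situ | C=C(OB([C@@H]1C[C@@H]2C[C@H]([C@H]1C)C2(C)C)[C@@H]1C[C@@H]2C[C@H]([C@H]1C)C2(C)C)C(C)(C)O[Si](CC)(CC)CC | intermediate
19 | diisopinocampheylboron aldolate of 20, formed in situ | C=C([C@H](OB([C@@H]1C[C@@H]2C[C@H]([C@H]1C)C2(C)C)[C@@H]1C[C@@H]2C[C@H]([C@H]1C)C2(C)C)CC(=O)C(C)(C)O[Si](CC)(CC)CC)[C@H]1C[C@H](O[Si](CC)(CC)CC)[C@@](C)(O[Si](CC)(CC)CC)[C@@H](OC(=O)/C(C)=C\C)[C@H]1O[Si](CC)(CC)CC | intermediate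
20 | (3′R)-aldol adduct (3′-OH, 5′-ketone, 6′-OTES) | C=C([C@H](O)CC(=O)C(C)(C)O[Si](CC)(CC)CC)[C@H]1C[C@H](O[Si](CC)(CC)CC)[C@@](C)(O[Si](CC)(CC)CC)[C@@H](OC(=O)/C(C)=C\C)[C@H]1O[Si](CC)(CC)CC | intermediate
21 | 3′-O-TES ether of 20 | C=C([C@H](O[Si](CC)(CC)CC)CC(=O)C(C)(C)O[Si](CC)(CC)CC)[C@H]1C[C@H](O[Si](CC)(CC)CC)[C@@](C)(O[Si](CC)(CC)CC)[C@@H](OC(=O)/C(C)=C\C)[C@H]1O[Si](CC)(CC)CC | intermediate
22 | (3′R,5′R)-5′-alcohol | C=C([C@H](O[Si](CC)(CC)CC)C[C@@H](O)C(C)(C)O[Si](CC)(CC)CC)[C@H]1C[C@H](O[Si](CC)(CC)CC)[C@@](C)(O[Si](CC)(CC)CC)[C@@H](OC(=O)/C(C)=C\C)[C@H]1O[Si](CC)(CC)CC | intermediate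
23 | penta-TES bis-angelate | C=C([C@H](O[Si](CC)(CC)CC)C[C@@H](OC(=O)/C(C)=C\C)C(C)(C)O[Si](CC)(CC)CC)[C@H]1C[C@H](O[Si](CC)(CC)CC)[C@@](C)(O[Si](CC)(CC)CC)[C@@H](OC(=O)/C(C)=C\C)[C@H]1O[Si](CC)(CC)CC | intermediate
24 | CNP0108485.1, (3R,5R)-3,6-dihydroxy-6-methyl-2-[(1R,2S,3S,4R,5S)-2,4,5-trihydroxy-4-methyl-3-{[(2Z)-2-methylbut-2-enoyl]oxy}cyclohexyl]hept-1-en-5-yl (2Z)-2-methylbut-2-enoate | C=C([C@H](O)C[C@@H](OC(=O)/C(C)=C\C)C(C)(C)O)[C@H]1C[C@H](O)[C@@](C)(O)[C@@H](OC(=O)/C(C)=C\C)[C@H]1O | target

**Step count and risks**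
Total step count: 15. Longest linear sequence: 13 steps (1–5, 7–9, 11–15 from (S)-carvone); steps 6 and 10 are side branches.

The three steps most likely to fail:

1. Step 11 (key aldol). The Ipc ligands may discriminate the aldehyde faces poorly with this hindered α-silyloxy methyl ketone, or enolisation by the bulky chloroborane may be sluggish. Fallback: setting out from 17, LiN(iPr)2/Me3SiCl gives the trimethylsilyl enol ether F8. A Lewis-base-catalysed Mukaiyama aldol of F8 with 15 (SiCl4, chiral binaphthyldiamine-derived bisphosphoramide, the antipode giving re-face attack, i-Pr2NEt, CH2Cl2, −78 °C; aqueous NaHCO3/KF work-up) comes back to the route at 20.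

2. Step 7 (stannylene-directed monoacylation). Acylation may spread over several of the four hydroxyls, or the acyl group may migrate between cis-vicinal oxygens. Fallback by temporary protection of C1–OH before the other hydroxyls exist: setting out from 6, neutral 4-methoxybenzylation (2-(4-methoxybenzyloxy)-4-methylquinoline, MeOTf, MgO, PhCF3) gives the C1 PMB ether F4. KOH in DMSO/H2O at 80 °C gives the PMB triol F5. TESOTf/2,6-lutidine gives the tris-TES PMB ether F6. DDQ in CH2Cl2/pH 7 buffer frees C1–OH to give the tris-TES alcohol F7. Acylation of this single hydroxyl with 10 (Et3N, toluene, 80 °C) comes back to the route at 13.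

3. Step 2 (Mitsunobu inversion). The activated α-ketol may eliminate and aromatise, or substitution may be incomplete at the hindered C6. Fallback by enolate epimerisation instead of substitution: setting out from 3, TBSCl/imidazole gives the trans silyl ether F1. Deprotonation at C6 (LiN(iPr)2, THF, −78 °C) and kinetic protonation with 2,6-di-tert-butylphenol from the face anti to the isopropenyl group gives the cis silyl ether F2. HF·pyridine gives cis-6-hydroxycarvone F3. 4-Nitrobenzoyl chloride/pyridine at 0 °C comes back to the route at 4.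

**Further compounds**
F1 | step 2 | trans-6-(tert-butyldimethylsilyloxy)carvone | C=C(C)[C@H]1CC=C(C)C(=O)[C@@H]1O[Si](C)(C)C(C)(C)C
F2 | step 2 | cis-6-(tert-butyldimethylsilyloxy)carvone | C=C(C)[C@H]1CC=C(C)C(=O)[C@H]1O[Si](C)(C)C(C)(C)C
F3 | step 2 | cis-6-hydroxycarvone | C=C(C)[C@H]1CC=C(C)C(=O)[C@H]1O
F4 | step 7 | 1β-O-(4-methoxybenzyl) ether of 6 | C=C(C)[C@H]1C[C@H]2O[C@@]2(C)[C@@H](OCc2ccc(OC)cc2)[C@H]1OC(=O)c1ccc(cc1)[N+](=O)[O-]
F5 | step 7 | 1β-O-(4-methoxybenzyl) ether of tetraol 8 | C=C(C)[C@H]1C[C@H](O)[C@@](C)(O)[C@@H](OCc2ccc(OC)cc2)[C@H]1O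
F6 | step 7 | 2,3,6-tris-O-TES ether of F5 | C=C(C)[C@H]1C[C@H](O[Si](CC)(CC)CC)[C@@](C)(O[Si](CC)(CC)CC)[C@@H](OCc2ccc(OC)cc2)[C@H]1O[Si](CC)(CC)CC
F7 | step 7 | 2,3,6-tris-O-TES ether of tetraol 8 (free 1β-OH) | C=C(C)[C@H]1C[C@H](O[Si](CC)(CC)CC)[C@@](C)(O[Si](CC)(CC)CC)[C@@H](O)[C@H]1O[Si](CC)(CC)CC
F8 | step 11 | trimethylsilyl enol ether of 17, 3-methyl-3-(triethylsilyloxy)-2-(trimethylsilyloxy)but-1-ene | C=C(O[Si](C)(C)C)C(C)(C)O[Si](CC)(CC)CC
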